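**Plan**

- Retrosynthesis: first the two O-alkyl bonds (benzyl on ring B, methyl on ring A) are cut, then the C1–C2 and C5–C6 bonds of ring A (Diels–Alder with loss of methanol). The enol-ester C–O bond then separates a ring B acid chloride from 4,4-dimethoxybut-3-en-2-one.
- Forward: ring B is built from 3,5-dimethoxytoluene (chlorine first, then the carboxyl carbon) and the enone from acetyl chloride and 1,1-dichloroethene. The dienolate is O-acylated, and ring A, the only ring formed, is closed last on the depside oxygen that is already in place.
- Enabling feature: ring A carries oxygen at C2 and C4, the ester at C1 and the methyl at C6. This 1,3-dioxygenated benzoate maps onto a 1,1,3-trioxygenated butadiene plus a but-2-ynoate.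
- Stereochemistry: the target has no stereocentre. Only regiochemistry matters: it is fixed by the symmetry of the chloroarene for ring B and by the polarisation of the diene for ring A.

Key step: step 10

Remark on the chemistry: the ring B phenol is carried as a benzyl ether, because an ortho acetal-type ether is not expected to survive acid chloride formation. Both ketene acetals are assumed to be handled under anhydrous, acid-free conditions.

**Route**

Step 1
Reactants: 1 acetyl chloride; 2 1,1-dichloroethene
Product: 4 4,4-dichlorobut-3-en-2-one, via 4,4,4-trichlorobutan-2-one 3 (not isolated)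
Conditions: AlCl3 (1.1 equiv), CH2Cl2, 0 °C → rt; ice/aq HCl; distillation (−HCl)
Reagents that add atoms: none
Why: The acylium ion formed with AlCl3 adds to the CH2 terminus of the alkene (Friedel–Crafts-type alkene acylation), the dichlorocarbenium ion captures chloride, and the β-trichloromethyl ketone loses HCl to give the conjugated dichlorovinyl ketone.

Step 2
Reactants: 4 4,4-dichlorobut-3-en-2-one
Product: 5 4,4-dimethoxybut-3-en-2-one
Conditions: NaOMe (2.1 equiv), MeOH, 0 °C → rt
Reagents that add atoms: NaOMe (sodium methoxide), [Na+].[O-]C
Why: Two successive conjugate addition–elimination events (vinylic nucleophilic substitution) should replace both β-chlorines of the enone by methoxide and give the push-pull acylketene dimethyl acetal.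

Step 3
Reactants: 6 3,5-dimethoxytoluene (1,3-dimethoxy-5-methylbenzene)
Product: 8 2-chloro-1,3-dimethoxy-5-methylbenzene, via (2,6-dimethoxy-4-methylphenyl)lithium 7 (not isolated)
Conditions: n-BuLi, TMEDA, THF, 0 °C → rt; then C2Cl6, −78 °C → rt
Reagents that add atoms: hexachloroethane, ClC(Cl)(Cl)C(Cl)(Cl)Cl
Why: In this directed ortho-metalation the two methoxy groups jointly direct lithiation to the carbon between them, and hexachloroethane transfers electrophilic chlorine to the aryllithium, so the chlorine is placed regiospecifically.

Step 4
Reactants: 8 2-chloro-1,3-dimethoxy-5-methylbenzene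
Product: 9 3-chloro-2,4-dimethoxy-6-methylbenzaldehyde
Conditions: Cl2CHOMe, TiCl4, CH2Cl2, 0 °C; then H2O
Reagents that add atoms: dichloromethyl methyl ether, COC(Cl)Cl; water, O
Why: In this Rieche formylation the two open ring positions are equivalent by symmetry and each is ortho and para to a methoxy group, so only one aldehyde can form.

Step 5
Reactants: 9 3-chloro-2,4-dimethoxy-6-methylbenzaldehyde
Product: 10 3-chloro-2-hydroxy-4-methoxy-6-methylbenzaldehyde
Conditions: BCl3 (1.2 equiv), CH2Cl2, −78 → 0 °C; then H2O
Reagents that add atoms: none
Why: In this chelation-controlled Lewis acid demethylation BCl3 is held between the aldehyde oxygen and the ortho methoxy oxygen and chloride removes that methyl group, while the para methoxy group cannot chelate and should stay.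

Step 6
Reactants: 10 3-chloro-2-hydroxy-4-methoxy-6-methylbenzaldehyde
Product: 11 2-(benzyloxy)-3-chloro-4-methoxy-6-methylbenzaldehyde
Conditions: BnBr, K2CO3, DMF, 60 °C
Reagents that add atoms: benzyl bromide, BrCc1ccccc1
Why: Williamson etherification of the phenoxide installs a benzyl ether that tolerates the oxidation, the acid chloride formation, the strong base and the heating that follow, and that BCl3 removes at the end.

Step 7
Reactants: 11 2-(benzyloxy)-3-chloro-4-methoxy-6-methylbenzaldehyde
Product: 12 2-(benzyloxy)-3-chloro-4-methoxy-6-methylbenzoic acid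
Conditions: NaClO2, NaH2PO4, 2-methylbut-2-ene, t-BuOH/H2O, rt
Reagents that add atoms: NaClO2 (sodium chlorite), [Na+].[O-]Cl=O
Why: The Pinnick oxidation converts the hindered aldehyde to the acid under buffered conditions, and 2-methylbut-2-ene traps the hypochlorous acid so that the electron-rich ring is not chlorinated.

Step 8
Reactants: 12 2-(benzyloxy)-3-chloro-4-methoxy-6-methylbenzoic acid
Product: 13 2-(benzyloxy)-3-chloro-4-methoxy-6-methylbenzoyl chloride
Conditions: (COCl)2, cat. DMF, CH2Cl2, 0 °C → rt; evaporation, used crude
Reagents that add atoms: oxalyl chloride, O=C(Cl)C(=O)Cl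
Why: Chloroiminium (Vilsmeier-type) catalysis turns the hindered acid into its chloride under conditions that the benzyl and methyl ethers tolerate.

Step 9
Reactants: 5 4,4-dimethoxybut-3-en-2-one; 13 2-(benzyloxy)-3-chloro-4-methoxy-6-methylbenzoyl chloride
Product: 15 4,4-dimethoxybuta-1,3-dien-2-yl 2-(benzyloxy)-3-chloro-4-methoxy-6-methylbenzoate, via potassium 4,4-dimethoxybuta-1,3-dien-2-olate 14 (not isolated)
Conditions: KN(SiMe3)2, THF, −78 °C; then 13, −78 → −20 °C; non-aqueous work-up (pentane, filtration), used crude
Reagents that add atoms: none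
Why: Kinetic deprotonation of the methyl ketone gives the cross-conjugated potassium dienolate, whose hard oxygen should be acylated by the hindered aroyl chloride (enol ester formation), in analogy to the O-silylation that gives the related 3-silyloxy dienes.

Step 10
Reactants: 15 4,4-dimethoxybuta-1,3-dien-2-yl 2-(benzyloxy)-3-chloro-4-methoxy-6-methylbenzoate; 16 methyl but-2-ynoate
Product: 18 methyl 4-{[2-(benzyloxy)-3-chloro-4-methoxy-6-methylbenzoyl]oxy}-2-methoxy-6-methylbenzoate, via cyclohexa-1,4-diene cycloadduct 17 (not isolated)
Conditions: 16 (5 equiv), toluene, 110 °C, sealed tube; then cat. pyridinium p-toluenesulfonate, CH2Cl2, rt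
Reagents that add atoms: none
Why: The three oxygen donors raise the HOMO of diene 15 and place its largest coefficient on the CH2 terminus, which bonds to the methyl-bearing β-carbon of 16 (C5–C6) while the ketene-acetal carbon bonds to the α-carbon (C1–C2) in a concerted, asynchronous (4+2) cycloaddition that may become stepwise. The closest known reaction type is the Diels–Alder benzannulation of 1,1-dialkoxy-3-silyloxybuta-1,3-dienes (Brassard- and Chan-type dienes) with alkynoates. Ring A, the only ring closed, arises by intermolecular (4+2) closure of a six-membered carbocycle as cyclohexa-1,4-diene 17, which aromatises by 1,4-elimination of methanol (the ring CH2 hydrogen and one of the geminal methoxy groups). No stereocentre is created. The selectivity needed is regiochemical, and it is secured by matching the nucleophilic CH2 terminus of the diene with the electrophilic β-carbon of the alkynoate, the orientation that puts the retained methoxy group ortho to the ester. Because the aroyloxy group already sits on the central diene carbon, the depside oxygen is fixed at C4 without any differentiation of phenols.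

Step 11
Reactants: 18 methyl 4-{[2-(benzyloxy)-3-chloro-4-methoxy-6-methylbenzoyl]oxy}-2-methoxy-6-methylbenzoate
Product: 19 methyl 4-[(3-chloro-2-hydroxy-4-methoxy-6-methylbenzoyl)oxy]-2-hydroxy-6-methylbenzoate
Conditions: BCl3 (4 equiv), CH2Cl2, −78 → 0 °C; then H2O
Reagents that add atoms: none
Why: BCl3 should cleave the benzyl ether quickly and then, by chelation to the methyl ester carbonyl, the ring A methoxy group ortho to it (Lewis acid dealkylation), whereas the 4'-methoxy group has no neighbouring carbonyl and both esters are expected to be inert at this temperature.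

**Compound list**

1 | acetyl chloride | CC(=O)Cl | starting material
2 | 1,1-dichloroethene | C=C(Cl)Cl | starting material
3 | 4,4,4-trichlorobutan-2-one (not isolated) | CC(=O)CC(Cl)(Cl)Cl | intermediate
4 | 4,4-dichlorobut-3-en-2-one | CC(=O)C=C(Cl)Cl | intermediate
5 | 4,4-dimethoxybut-3-en-2-one | CC(=O)C=C(OC)OC | intermediate
6 | 3,5-dimethoxytoluene (1,3-dimethoxy-5-methylbenzene) | COc1cc(C)cc(OC)c1 | starting material
7 | (2,6-dimethoxy-4-methylphenyl)lithium (not isolated) | [Li]c1c(OC)cc(C)cc1OC | intermediate
8 | 2-chloro-1,3-dimethoxy-5-methylbenzene | COc1cc(C)cc(OC)c1Cl | intermediate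
9 | 3-chloro-2,4-dimethoxy-6-methylbenzaldehyde | O=Cc1c(C)cc(OC)c(Cl)c1OC | intermediate
10 | 3-chloro-2-hydroxy-4-methoxy-6-methylbenzaldehyde | O=Cc1c(C)cc(OC)c(Cl)c1O | intermediate
11 | 2-(benzyloxy)-3-chloro-4-methoxy-6-methylbenzaldehyde | O=Cc1c(C)cc(OC)c(Cl)c1OCc1ccccc1 | intermediate
12 | 2-(benzyloxy)-3-chloro-4-methoxy-6-methylbenzoic acid | OC(=O)c1c(C)cc(OC)c(Cl)c1OCc1ccccc1 | intermediate
13 | 2-(benzyloxy)-3-chloro-4-methoxy-6-methylbenzoyl chloride | ClC(=O)c1c(C)cc(OC)c(Cl)c1OCc1ccccc1 | intermediate
14 | potassium 4,4-dimethoxybuta-1,3-dien-2-olate (not isolated) | [K+].[O-]C(=C)C=C(OC)OC | intermediate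
15 | 4,4-dimethoxybuta-1,3-dien-2-yl 2-(benzyloxy)-3-chloro-4-methoxy-6-methylbenzoate | C=C(OC(=O)c1c(C)cc(OC)c(Cl)c1OCc1ccccc1)C=C(OC)OC | intermediate
16 | methyl but-2-ynoate | CC#CC(=O)OC | starting material
17 | methyl 4-{[2-(benzyloxy)-3-chloro-4-methoxy-6-methylbenzoyl]oxy}-6,6-dimethoxy-2-methylcyclohexa-1,4-diene-1-carboxylate (not isolated) | COC(=O)C1=C(C)CC(OC(=O)c2c(C)cc(OC)c(Cl)c2OCc2ccccc2)=CC1(OC)OC | intermediate
18 | methyl 4-{[2-(benzyloxy)-3-chloro-4-methoxy-6-methylbenzoyl]oxy}-2-methoxy-6-methylbenzoate | COC(=O)c1c(C)cc(OC(=O)c2c(C)cc(OC)c(Cl)c2OCc2ccccc2)cc1OC | intermediate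
19 | methyl 4-[(3-chloro-2-hydroxy-4-methoxy-6-methylbenzoyl)oxy]-2-hydroxy-6-methylbenzoate | COC(=O)c1c(C)cc(OC(=O)c2c(C)cc(OC)c(Cl)c2O)cc1O | target

**Summary**

Total step count: 11.
Longest linear sequence: 9 steps (steps 3 to 11, from 3,5-dimethoxytoluene 6 to target 19).

Steps most likely to fail:

1. Step 10. The cycloaddition with the β-methyl alkynoate may be slow enough that thermal decomposition, polymerisation or adventitious hydrolysis of the ketene acetal outruns ring formation. Fallback: setting out from 15, the dienophile is changed to commercial methyl buta-2,3-dienoate (C=C=CC(=O)OC), whose conjugated allenic double bond is a much better dienophile. The CH2 terminus of 15 should bond to the central allene carbon and the ketene-acetal carbon to the ester-bearing carbon, so the same two ring bonds form at lower temperature (toluene, 40–60 °C). This would give methyl 4-{[2-(benzyloxy)-3-chloro-4-methoxy-6-methylbenzoyl]oxy}-2,2-dimethoxy-6-methylidenecyclohex-3-ene-1-carboxylate F1 (racemic, not isolated). F1 loses methanol and tautomerises (exocyclic methylene to aryl methyl) under the same acid catalysis, and the route is rejoined at 18.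

2. Step 9. The ambident dienolate may be acylated on carbon instead of oxygen, and the acyloxy ketene acetal may hydrolyse during isolation. Fallback: setting out from 5, the depside bond is made after the benzannulation. Silylation (Me3SiCl, Et3N, cat. ZnCl2) gives 1,1-dimethoxy-3-(trimethylsilyloxy)buta-1,3-diene F2. Heating F2 with 16 forms the same C1–C2 and C5–C6 bonds and, after loss of methanol, gives methyl 2-methoxy-6-methyl-4-(trimethylsilyloxy)benzoate F3. Dilute aqueous HCl in THF frees methyl 4-hydroxy-2-methoxy-6-methylbenzoate F4. Acylation of this single free phenol with 13 (Et3N, cat. DMAP, CH2Cl2) rejoins the route at 18.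

3. Step 11. The ring A methyl ether may be cleaved incompletely, or longer exposure to excess Lewis acid may erode selectivity through attack on the 4'-methoxy group or on the aryl ester. Fallback: setting out from 18, the two deprotections are separated into orthogonal operations. Hydrogenolysis (H2, Pd/C, EtOAc, rt, short reaction time to spare the aryl chloride) gives methyl 4-[(3-chloro-2-hydroxy-4-methoxy-6-methylbenzoyl)oxy]-2-methoxy-6-methylbenzoate F5. The single chelated methoxy group of F5 is then removed with MgI2 etherate (toluene/Et2O, 60 °C), which acts only on ethers ortho to a carbonyl, and the route is rejoined at 19.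

**Further compounds**

F1 | step 10 | methyl 4-{[2-(benzyloxy)-3-chloro-4-methoxy-6-methylbenzoyl]oxy}-2,2-dimethoxy-6-methylidenecyclohex-3-ene-1-carboxylate (racemic) | COC(=O)C1C(=C)CC(OC(=O)c2c(C)cc(OC)c(Cl)c2OCc2ccccc2)=CC1(OC)OC
F2 | step 9 | 1,1-dimethoxy-3-(trimethylsilyloxy)buta-1,3-diene | C=C(O[Si](C)(C)C)C=C(OC)OC
F3 | step 9 | methyl 2-methoxy-6-methyl-4-(trimethylsilyloxy)benzoate | COC(=O)c1c(C)cc(O[Si](C)(C)C)cc1OC
F4 | step 9 | methyl 4-hydroxy-2-methoxy-6-methylbenzoate | COC(=O)c1c(C)cc(O)cc1OC
F5 | step 11 | methyl 4-[(3-chloro-2-hydroxy-4-methoxy-6-methylbenzoyl)oxy]-2-methoxy-6-methylbenzoate | COC(=O)c1c(C)cc(OC(=O)c2c(C)cc(OC)c(Cl)c2O)cc1OC
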